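The earlier runs and the new flask stem from a simulated flask with constants of no real substance; noise was put on by code.

4 questions stand on this flask, and one quantity serves the first three: the free monomer concentration at which its two exits take it equally fast.

| setting | birch | cedar | oak | flask |
|---|---|---|---|---|
| free monomer | 0.42 M | 0.66 M | 0.30 M | 0.30 M |
| initiator | 7.5 mM (in portions, 2) | 7.5 mM (in portions, 2) | 11 mM (in portions, 2) | 7.5 mM (in portions, 2) |
| remark | run made earlier; portions every 30 h | run made earlier; portions every 30 h | run made earlier; portions every 30 h | the portions of initiator follow each other after 30 h, the first at the start |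
| time |  |  |  | 2.5 d |

- birch (time / h: monomer in chains / %, homo dimer / %): 6.00: 4, 30; 12.0: 8, 38; 20.0: 13, 47; 25.0: 19, 52; 30.0: 15, 55; 40.0: 22, 58
- cedar (time / h: monomer in chains / %, homo dimer / %): 6.00: 3, 36; 12.0: 5, 44; 20.0: 10, 55; 25.0: 15, 59; 30.0: 15, 64; 40.0: 16, 69
- oak (time / h: monomer in chains / %, homo dimer / %): 8.00: 6, 22; 15.0: 11, 34; 20.0: 13, 43; 30.0: 23, 47; 40.0: 29, 45

(scatter of a reading: 2 percentage points)

1. the monomer in chains in the flask at 2.5 d, as a percentage of the free monomer charged
2. the homo dimer in the flask at 2.5 d, as a percentage of the free monomer charged
3. the free monomer in the flask at 2.5 d, as a percentage of the free monomer charged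
4. concentration of living end at 2.5 d, in M

- percent here means free monomer units held: one homo dimer counts as two

Let M be free monomer. Dimer formation removes it at D·M·M, and chain growth at g·M, with g a pseudo-first-order constant that carries the living ends. Oak's first reading of homo dimer gives

D = 0.127 /M/h

Birch, which has the flask's initiator, gives from 20.0 h to 40.0 h

g = 0.0150 /h

But these readings scatter. Oak's last interval, scaled by initiator on the assumption of proportion, gives 0.0146 /h, so g stands. The crossover concentration is then

M* = g/D = 0.118 M

The flask starts higher than M*, so dimer leads at the start, and chains lead once free monomer falls below M*. With both exits acting, the sum of the reciprocals of M and M* grows as exp(g·t), and chains gain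

U = M*·ln[(1 + Ms/M*)/(1 + Me/M*)]

where Ms and Me are M at the start and end of a stretch. One stretch gives 16.2% free monomer and 36.2% monomer in chains.

The objection is that birch's first 20.0 h give g = 0.00929 /h, lower than the late value. So the flask is solved in two stretches joined at the second portion, at 30 h: 0.114 M free monomer there, and at 2.5 d

free monomer 0.0537 M, or 17.9%
chains 0.0858 M, or 28.6%
dimer, the remainder, 53.5%

The living end is carried inside g, so this reckoning leaves it open.

The forecast differs: 32% monomer in chains, 48% homo dimer, 20% free monomer, 0.005 M living end, with the words "Dimer slowly releases monomer, ending near 48%".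

The flask gives 27.5% monomer in chains, 54.9% homo dimer, 16.5% free monomer and 0.00377 M living end.

    free monomer + living end → monomer in chains + living end, rate k1*[living end]*[free monomer] (k = 0.00130 /M/s)
    2 free monomer → homo dimer (k = 1.81 × 10⁻⁵ /M/s)
    initiator + monomer in chains → spent initiator (k = 3.20 × 10⁻⁴ /M/s)
    free monomer + initiator → living end + monomer in chains (k = 8.08 × 10⁻⁵ /M/s)

Dimer in the flask rises from 47.2% at 1.25 d to 54.9% at 2.50 d. Free monomer in the flask ends at 0.0494 M, below M* by a factor 2.39, and at that time it goes into chains 2.7 times as fast as into homo dimer. Monomer in chains in the flask stands at 27.5% in part because homo dimer formation takes free monomer: in the same run with that path taken away, monomer in chains reaches 58.2%.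

A second flask, with 1.2 M of free monomer, starts at ten times M*. The same two stretches give 0.182 M of free monomer at 30 h, then 0.0743 M, which is 6.19% free monomer and 14.2% monomer in chains. Computed, that flask holds 5.23% free monomer and 16.9% monomer in chains.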